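A direct plan would monosilylate iodoresorcinol A1 to iodophenol A2, join A2 with the chromenyl alkyne A3 and CO in a palladium-catalysed carbonylative annulation to flavone A4, and set C2 by an asymmetric copper hydride conjugate reduction before desilylation.
Its weakest steps would be:
- the monosilylation of A1, since the two hydroxyls differ only in their ortho neighbours and the protecting-group changes around it would add length without complexity;
- the carbonylative annulation, since two hindered, electron-rich partners would have to take up CO faster than they couple directly;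
- the conjugate reduction of A4, since hydride delivery with high facial selectivity to a β-carbon bearing an ortho-silyloxyaryl group is poorly precedented.

The route rests on the C2–C1' bond between ring C and ring B, and exploits that C2 is the β-carbon of the enone C2=C3–C4=O of ring C. Ring C is made early as an achiral 8-prenylchromone, and ring B arrives as an arylboronic acid in a rhodium-catalysed enantioselective 1,4-addition. This one operation would join two fragments of similar size at the only stereocentre and set its S configuration. No flavone, carbon monoxide or reduction is needed, and the phenols are told apart by construction: on ring A by the hydrogen-bonded ortho-hydroxyketone, on ring B by the bromine position of the starting resorcinol.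

Key step: step 10

Lettering: ring A is the benzo ring of the chroman-4-one, ring C its pyranone ring, ring B the benzene ring of the chromene at C2; C1' is the ring B carbon bonded to C2.
Assumption: the (S,S) diene ligand is taken to deliver the aryl group to the face that gives 2S, by analogy with its sense of induction with cyclic enones; the (R,R) ligand would be used if a trial run showed the opposite sense.

Step 1
Reactants: 1 1-(2,4-dihydroxyphenyl)ethanone (2,4-dihydroxyacetophenone); 2 3-chloro-3-methylbut-1-yne
Product: 3 1-[2-hydroxy-4-(2-methylbut-3-yn-2-yloxy)phenyl]ethanone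
Conditions: K2CO3, KI (0.2 equiv), CuI (5 mol %), acetone, 55 °C
Reagents that add atoms: none
Why: Williamson-type O-alkylation with the tertiary propargylic chloride, assisted by copper, should occur only at the 4-hydroxyl, because the 2-hydroxyl is held in a hydrogen bond to the ketone and is much less nucleophilic.

Step 2
Reactants: 3 1-[2-hydroxy-4-(2-methylbut-3-yn-2-yloxy)phenyl]ethanone
Product: 4 1-[2-hydroxy-4-(2-methylbut-3-en-2-yloxy)phenyl]ethanone
Conditions: H2 (1 atm), Pd/CaCO3 poisoned with Pb(OAc)2 (Lindlar catalyst), quinoline, EtOAc, rt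
Reagents that add atoms: none
Why: Lindlar semihydrogenation of the terminal alkyne should stop at the alkene on the poisoned palladium surface and leave the aryl ketone and the tertiary aryl ether untouched.

Step 3
Reactants: 4 1-[2-hydroxy-4-(2-methylbut-3-en-2-yloxy)phenyl]ethanone
Product: 5 1-[2,4-dihydroxy-3-(3-methylbut-2-enyl)phenyl]ethanone
Conditions: N,N-diethylaniline, 130 °C
Reagents that add atoms: none
Why: Aromatic Claisen rearrangement ([3,3]-sigmatropic shift) of the 1,1-dimethylallyl aryl ether should deliver the allyl terminus to C3, the ortho carbon favoured by the bond fixation of the chelated ortho-hydroxyketone, and rearomatisation gives the normal prenyl group between the two hydroxyls.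

Step 4
Reactants: 5 1-[2,4-dihydroxy-3-(3-methylbut-2-enyl)phenyl]ethanone
Product: 6 1-[2-hydroxy-4-(methoxymethoxy)-3-(3-methylbut-2-enyl)phenyl]ethanone
Conditions: MOMCl (1.1 equiv), i-Pr2NEt, CH2Cl2, 0 °C → rt
Reagents that add atoms: chloromethyl methyl ether, COCCl
Why: O-alkylation with the chloromethyl ether should go at the free 4-hydroxyl, while the chelated 2-hydroxyl stays free for the ring closure of the next step.

Step 5
Reactants: 6 1-[2-hydroxy-4-(methoxymethoxy)-3-(3-methylbut-2-enyl)phenyl]ethanone
Product: 8 7-(methoxymethoxy)-8-(3-methylbut-2-enyl)-4H-chromen-4-one, via enaminone 7 (not isolated)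
Conditions: Me2NCH(OMe)2 (3 equiv), toluene, 95 °C; concentrate; then glacial AcOH, 60 °C
Reagents that add atoms: N,N-dimethylformamide dimethyl acetal, COC(OC)N(C)C
Why: Condensation of the methyl ketone with the formamide acetal gives the enaminone, and under weak acid the ortho-hydroxyl adds to its β-carbon and dimethylamine is lost (6-endo addition–elimination), a standard chromone synthesis that closes the six-membered pyranone ring O1–C2=C3–C4(=O) and that the MOM ether and the prenyl group should tolerate.

Step 6
Reactants: 9 4-bromobenzene-1,3-diol (4-bromoresorcinol); 10 3-methylbut-2-enoic acid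
Product: 12 6-bromo-7-hydroxy-2,2-dimethylchroman-4-one, via aryl enone 11 (not isolated)
Conditions: P2O5/MeSO3H (1:10 w/w), 70 °C
Reagents that add atoms: none
Why: Friedel–Crafts acylation should take place at the only open carbon that is ortho to one hydroxyl and para to the other, and the ortho-hydroxyl then closes the chromanone by intramolecular oxa-Michael addition to the enone, so that bromine ends up at C6 next to the free 7-hydroxyl.

Step 7
Reactants: 12 6-bromo-7-hydroxy-2,2-dimethylchroman-4-one
Product: 13 6-bromo-7-(methoxymethoxy)-2,2-dimethylchroman-4-one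
Conditions: MOMCl, i-Pr2NEt, CH2Cl2, 0 °C → rt
Reagents that add atoms: chloromethyl methyl ether, COCCl
Why: O-alkylation of the acidic phenol gives a MOM ether that is small enough to sit ortho to the later carbon–boron bond and that stabilises the aryllithium of step 9 by coordination.

Step 8
Reactants: 13 6-bromo-7-(methoxymethoxy)-2,2-dimethylchroman-4-one
Product: 16 6-bromo-7-(methoxymethoxy)-2,2-dimethyl-2H-chromene, via chromanol 14 (not isolated), via mesylate 15 (not isolated)
Conditions: NaBH4, MeOH/THF, 0 °C; then MsCl, Et3N, CH2Cl2, 0 → 40 °C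
Reagents that add atoms: none
Why: Borohydride reduction gives the benzylic alcohol, whose mesylate ionises readily to a cation stabilised by the ring oxygen and the para MOM-oxygen and loses the C3 proton to triethylamine (E1 elimination), forming the chromene double bond under basic conditions that keep the MOM ether.

Step 9
Reactants: 16 6-bromo-7-(methoxymethoxy)-2,2-dimethyl-2H-chromene
Product: 19 [7-(methoxymethoxy)-2,2-dimethyl-2H-chromen-6-yl]boronic acid, via aryllithium 17 (not isolated), via lithium borate 18 (not isolated)
Conditions: n-BuLi, THF, −78 °C; B(Oi-Pr)3, −78 °C → rt; aq. NH4Cl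
Reagents that add atoms: triisopropyl borate, CC(C)OB(OC(C)C)OC(C)C; water, O
Why: Bromine–lithium exchange at −78 °C is faster than any deprotonation and gives an aryllithium held by the ortho MOM oxygen, which is trapped by the borate ester (electrophilic borylation) and hydrolysed to the boronic acid, so that boron sits exactly where bromine was.

Step 10
Reactants: 8 7-(methoxymethoxy)-8-(3-methylbut-2-enyl)-4H-chromen-4-one; 19 [7-(methoxymethoxy)-2,2-dimethyl-2H-chromen-6-yl]boronic acid
Product: 20 (2S)-7-(methoxymethoxy)-2-[7-(methoxymethoxy)-2,2-dimethyl-2H-chromen-6-yl]-8-(3-methylbut-2-enyl)-2,3-dihydro-4H-chromen-4-one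
Conditions: [RhCl(C2H4)2]2 (2.5 mol %), (S,S)-Ph-bod [(1S,4S)-2,5-diphenylbicyclo[2.2.2]octa-2,5-diene] (5.5 mol %), KOH (10 mol %), 19 (1.8 equiv), 1,4-dioxane/H2O (10:1), 30 °C
Reagents that add atoms: none
Why: Transmetalation of 19 to the hydroxo complex of monovalent rhodium gives an arylrhodium species, the C2=C3 bond of chromone 8 inserts into the aryl–rhodium bond with the aryl group going to C2, and water protonates the resulting oxa-π-allyl rhodium enolate at C3, which releases the ketone and returns the hydroxo complex. The closest known reaction type is the rhodium-catalysed asymmetric 1,4-addition of arylboronic acids to chromones, which gives 2-arylchroman-4-ones. No ring is closed; the bond formed is C2–C1', which joins the half that holds rings A and C to ring B. The new stereocentre C2 is controlled by the twofold-symmetric chiral diene on rhodium, which leaves one face of the coordinated enone open in the insertion step, so that the aryl group should enter on the face that makes C2 S. The step needs insertion to outrun protodeboronation of the electron-rich boronic acid, which the small MOM group ortho to boron, the excess of 19, the high activity of diene–rhodium catalysts and the low temperature should secure, and it needs 1,4-addition without opening of ring C, which fast protonation of the enolate in aqueous dioxane and the low base loading should secure. The prenyl and chromene alkenes are unactivated and should not insert into the aryl–rhodium bond.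

Step 11
Reactants: 20 (2S)-7-(methoxymethoxy)-2-[7-(methoxymethoxy)-2,2-dimethyl-2H-chromen-6-yl]-8-(3-methylbut-2-enyl)-2,3-dihydro-4H-chromen-4-one
Product: 21 (2S)-7-hydroxy-2-(7-hydroxy-2,2-dimethyl-2H-chromen-6-yl)-8-(3-methylbut-2-enyl)-2,3-dihydro-4H-chromen-4-one
Conditions: HCl (2 M in MeOH), THF, rt
Reagents that add atoms: none
Why: Acid-catalysed acetal exchange with methanol removes both MOM groups as dimethoxymethane at room temperature, conditions under which the ortho-prenylphenol should not cyclise, the chromene should not add methanol, and C2, which is not enolisable and whose C2–O1 bond is kept from ionising by the electron-withdrawing C4 carbonyl, should keep its S configuration.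

Compound list
1 | 1-(2,4-dihydroxyphenyl)ethanone (2,4-dihydroxyacetophenone) | CC(=O)c1ccc(O)cc1O | starting material
2 | 3-chloro-3-methylbut-1-yne | C#CC(C)(C)Cl | starting material
3 | 1-[2-hydroxy-4-(2-methylbut-3-yn-2-yloxy)phenyl]ethanone | CC(=O)c1ccc(OC(C)(C)C#C)cc1O | intermediate
4 | 1-[2-hydroxy-4-(2-methylbut-3-en-2-yloxy)phenyl]ethanone | CC(=O)c1ccc(OC(C)(C)C=C)cc1O | intermediate
5 | 1-[2,4-dihydroxy-3-(3-methylbut-2-enyl)phenyl]ethanone | CC(=O)c1ccc(O)c(CC=C(C)C)c1O | intermediate
6 | 1-[2-hydroxy-4-(methoxymethoxy)-3-(3-methylbut-2-enyl)phenyl]ethanone | CC(=O)c1ccc(OCOC)c(CC=C(C)C)c1O | intermediate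
7 | (E)-3-(dimethylamino)-1-[2-hydroxy-4-(methoxymethoxy)-3-(3-methylbut-2-enyl)phenyl]prop-2-en-1-one | CN(C)/C=C/C(=O)c1ccc(OCOC)c(CC=C(C)C)c1O | intermediate
8 | 7-(methoxymethoxy)-8-(3-methylbut-2-enyl)-4H-chromen-4-one | CC(C)=CCc1c(OCOC)ccc2c1OC=CC2=O | intermediate
9 | 4-bromobenzene-1,3-diol (4-bromoresorcinol) | Oc1ccc(Br)c(O)c1 | starting material
10 | 3-methylbut-2-enoic acid | CC(C)=CC(=O)O | starting material
11 | 1-(5-bromo-2,4-dihydroxyphenyl)-3-methylbut-2-en-1-one | CC(C)=CC(=O)c1cc(Br)c(O)cc1O | intermediate
12 | 6-bromo-7-hydroxy-2,2-dimethylchroman-4-one | CC1(C)CC(=O)c2cc(Br)c(O)cc2O1 | intermediate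
13 | 6-bromo-7-(methoxymethoxy)-2,2-dimethylchroman-4-one | CC1(C)CC(=O)c2cc(Br)c(OCOC)cc2O1 | intermediate
14 | 6-bromo-7-(methoxymethoxy)-2,2-dimethylchroman-4-ol (racemic) | CC1(C)CC(O)c2cc(Br)c(OCOC)cc2O1 | intermediate
15 | 6-bromo-7-(methoxymethoxy)-2,2-dimethylchroman-4-yl methanesulfonate (racemic) | CC1(C)CC(OS(C)(=O)=O)c2cc(Br)c(OCOC)cc2O1 | intermediate
16 | 6-bromo-7-(methoxymethoxy)-2,2-dimethyl-2H-chromene | CC1(C)C=Cc2cc(Br)c(OCOC)cc2O1 | intermediate
17 | [7-(methoxymethoxy)-2,2-dimethyl-2H-chromen-6-yl]lithium | [Li]c1cc2C=CC(C)(C)Oc2cc1OCOC | intermediate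
18 | lithium triisopropoxy[7-(methoxymethoxy)-2,2-dimethyl-2H-chromen-6-yl]borate | [Li+].CC(C)O[B-](OC(C)C)(OC(C)C)c1cc2C=CC(C)(C)Oc2cc1OCOC | intermediate
19 | [7-(methoxymethoxy)-2,2-dimethyl-2H-chromen-6-yl]boronic acid | COCOc1cc2OC(C)(C)C=Cc2cc1B(O)O | intermediate
20 | (2S)-7-(methoxymethoxy)-2-[7-(methoxymethoxy)-2,2-dimethyl-2H-chromen-6-yl]-8-(3-methylbut-2-enyl)-2,3-dihydro-4H-chromen-4-one | CC(C)=CCc1c(OCOC)ccc2c1O[C@H](c1cc3c(cc1OCOC)OC(C)(C)C=C3)CC2=O | intermediate
21 | (2S)-7-hydroxy-2-(7-hydroxy-2,2-dimethyl-2H-chromen-6-yl)-8-(3-methylbut-2-enyl)-2,3-dihydro-4H-chromen-4-one | CC(C)=CCc1c(O)ccc2c1O[C@H](c1cc3c(cc1O)OC(C)(C)C=C3)CC2=O | target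

Total step count: 11. Longest linear sequence: 7 steps (steps 1 to 5, then 10 and 11).

Steps most likely to fail

Step 10. Protodeboronation of the electron-rich, ortho-substituted boronic acid could outrun insertion into the deactivated 7-alkoxychromone, or the facial selectivity could be insufficient. The fallback changes the bond that closes the skeleton to O1–C2; it sets out from bromide 16 and acetophenone 6 and comes back at 20. Bromide 16 would be lithiated as in step 9 and formylated with DMF to 7-(methoxymethoxy)-2,2-dimethyl-2H-chromene-6-carbaldehyde F1. Claisen–Schmidt condensation of F1 with 6 (KOH, EtOH, rt) should give (E)-1-[2-hydroxy-4-(methoxymethoxy)-3-(3-methylbut-2-enyl)phenyl]-3-[7-(methoxymethoxy)-2,2-dimethyl-2H-chromen-6-yl]prop-2-en-1-one F2. Intramolecular oxa-Michael addition of F2 under a quinine- or quinidine-derived bifunctional thiourea (pseudoenantiomer matched to the required 2S configuration) would close ring C to 20. Such closures of unactivated 2'-hydroxychalcones are usually only moderately selective, so enantiopurity would be secured by preparative chromatography on a chiral stationary phase.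

Step 11. Acid could cause ionisation processes: addition of methanol to the chromene, cyclisation of the prenyl group onto the freed phenol, or loss of configuration at C2 through opening of ring C. The fallback replaces protic acetal exchange by a trans-protection under non-protic conditions; it sets out from 20 and comes back at 21. TMSOTf and 2,2'-bipyridyl in CH2Cl2 at 0 °C would convert both aryl MOM ethers into silyl ethers, giving (2S)-2-[2,2-dimethyl-7-(trimethylsilyloxy)-2H-chromen-6-yl]-8-(3-methylbut-2-enyl)-7-(trimethylsilyloxy)-2,3-dihydro-4H-chromen-4-one F3, which would be hydrolysed to 21 by water at neutral pH during work-up.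

Step 3. The allyl group could migrate to the other ortho carbon (C5), or the ortho-prenylphenol formed could cyclise further at the temperature of the rearrangement. The fallback replaces the sigmatropic route by direct C-alkylation; it sets out from 1 and comes back at 5, bypassing steps 1 to 3. The dianion of 1 in aqueous KOH would be treated with prenyl bromide (1-bromo-3-methylbut-2-ene) at rt. C-alkylation goes mainly at C3 between the two oxygens, and 5 would be separated from the O-alkylated and C5 isomers by chromatography. This is a shorter but lower-yielding entry that makes no compound outside the list (F0).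

Further compounds
F1 | step 10 | 7-(methoxymethoxy)-2,2-dimethyl-2H-chromene-6-carbaldehyde | O=Cc1cc2C=CC(C)(C)Oc2cc1OCOC
F2 | step 10 | (E)-1-[2-hydroxy-4-(methoxymethoxy)-3-(3-methylbut-2-enyl)phenyl]-3-[7-(methoxymethoxy)-2,2-dimethyl-2H-chromen-6-yl]prop-2-en-1-one | COCOc1ccc(C(=O)/C=C/c2cc3C=CC(C)(C)Oc3cc2OCOC)c(O)c1CC=C(C)C
F3 | step 11 | (2S)-2-[2,2-dimethyl-7-(trimethylsilyloxy)-2H-chromen-6-yl]-8-(3-methylbut-2-enyl)-7-(trimethylsilyloxy)-2,3-dihydro-4H-chromen-4-one | CC(C)=CCc1c(O[Si](C)(C)C)ccc2c1O[C@H](c1cc3c(cc1O[Si](C)(C)C)OC(C)(C)C=C3)CC2=O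
F0 | step 3 | none | none
A1 | direct plan | 4-iodo-2-(3-methylbut-2-enyl)benzene-1,3-diol | Ic1ccc(O)c(CC=C(C)C)c1O
A2 | direct plan | 6-iodo-2-(3-methylbut-2-enyl)-3-(triisopropylsilyloxy)phenol | Ic1ccc(O[Si](C(C)C)(C(C)C)C(C)C)c(CC=C(C)C)c1O
A3 | direct plan | 6-ethynyl-2,2-dimethyl-7-(triisopropylsilyloxy)-2H-chromene | C#Cc1cc2c(cc1O[Si](C(C)C)(C(C)C)C(C)C)OC(C)(C)C=C2
A4 | direct plan | 2-[2,2-dimethyl-7-(triisopropylsilyloxy)-2H-chromen-6-yl]-8-(3-methylbut-2-enyl)-7-(triisopropylsilyloxy)-4H-chromen-4-one | CC(C)=CCc1c(O[Si](C(C)C)(C(C)C)C(C)C)ccc2c1OC(c1cc3c(cc1O[Si](C(C)C)(C(C)C)C(C)C)OC(C)(C)C=C3)=CC2=O
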